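**Remark on the reading of the target.** The SMILES is read as 8,5',6'-triprenylquercetin. Flavone numbering is used for every flavonoid compound: O1, C2, C3, C4, C4a, C5 to C8, C8a in rings C and A, and C1' to C6' in ring B.

## Analysis of the target

Broussoflavonol G is an achiral flavonol. It has the quercetin skeleton: benzo ring A fused at C4a–C8a to pyranone ring C, with catechol ring B on C2. Hydroxyls stand at C3, C5, C7, C3' and C4', and prenyl groups at C8, C5' and C6'. There is no stereocentre, so the whole problem is one of position.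

Ring B is pentasubstituted, with C1' (chromonyl), C6' and C5' (prenyl), C4' and C3' (OH) in a row. The C6' prenyl group is ortho to the C2–C1' bond and would crowd any ring B aldehyde or acid used to build ring C.

The feature that the plan uses is this: every prenylated carbon lies ortho or para to a phenolic oxygen. C8 is para to O5 across ring A, C6' is para to O3' across ring B, and C5' is ortho to O4'.

The sensitive groups are three trisubstituted alkenes, two of them beside free phenols (C8/O7 and C5'/O4') and so prone to acid-induced chroman closure. The catechol and the 3-hydroxy-4-pyranone oxidise easily in base and air. The alkenes rule out hydrogenolysis, peracids and electrophilic halogen late in the route.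

The difficulty is the regiocontrol of three C-prenylations on an electron-rich core (C8 against C6, C5' and C6' against C2'), together with the congestion around C6'.

## Retrosynthetic reasoning

**16 from 14.** The last disconnection cuts the two acetal O–CH2 bonds at O3 and O7. These acetals keep O3 and O7 inert during the key step: they cannot migrate and they leave no acidic OH. Their removal needs only dilute acid and passes through mono-acetal 15.

**14 from 11 (key disconnection).** The three aryl–CH2 bonds at C8, C5' and C6' are cut at once. Each C5 unit is put back on the oxygen from which a [3,3] path leads to its carbon: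
- a prenyl ether on O5 (Claisen shift to C6, Cope shift to C8);
- a prenyl ether on O3' (Claisen shift to C2' or C4', Cope shift to C6');
- a 1,1-dimethylallyl ether on O4' (Claisen shift to C5' with allyl inversion).

Compound 11 is an isomer of 14 with no C-prenyl bond and an uncrowded ring B. The gain is twofold. The positional problem of three C-prenylations becomes a problem of O-alkylation, which acidity differences solve on small fragments. Ring C can also be made while ring B is still unhindered. The forward reaction has to run one ortho shift and two para relays in one flask, through 12 and 13, without stopping at a 1,1-dimethylallyl phenol at C6 or C2'.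

**11 from 10.** The O3–CH2 acetal bond is cut. O3 is capped only after ring C exists, because the ring-forming oxidation delivers it free.

**10 from 8.** Ring C is opened at O1–C2 and at the C3–O bond, which is the Algar–Flynn–Oyamada oxidative cyclisation of a 2'-hydroxychalcone, passing through 9. This cut is chosen over C2–C1' or C4–C4a because the reaction runs in cold base and so tolerates acid-labile allyl ethers and isolated alkenes. It is also applied to a chalcone whose ring B has no ortho substituent, which favours six-ring closure.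

**8 from 6 and 3.** The Cα=Cβ bond (the later C3–C2 bond) is cut by aldol condensation, through 7, into ring A ketone 6 and ring B aldehyde 3. This is the most convergent split of the C15 skeleton.

**3 from 2 from 1.** The two ring B ether bonds are cut. The tertiary ether goes first onto the more acidic 4-OH of 1 (para to the formyl group), and the prenyl ether then onto the remaining 3-OH. This order decides which oxygen carries which group, and so decides C5' against C6'.

**6 from 5 from 4.** On ring A the acetal goes onto the only hydroxyl of 4 that is not hydrogen-bonded to the acetyl group (the future O7). The prenyl ether goes onto one of the two equivalent chelated hydroxyls (the future O5). The other stays free as the future O1.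

## Alternatives that were turned down

**Alternative 1:** (the textbook route) Ring C is cut at O1–C2 and Cα–Cβ, with all three prenyl groups already on carbon. The forward key step is Claisen–Schmidt condensation of diprenyl aldehyde A1 with C-prenylated ketone A2 to chalcone A3, followed by Algar–Flynn–Oyamada oxidation and acetal cleavage.
- The key step forms none of the bonds that are hard here. Each prenyl bond needs its own solution: two tin-mediated cross-couplings on ring B for A1, and a C-prenylation of the phloroglucinol ring for A2 that competes with O- and bis-alkylation.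
- In A3 the β-carbon carries an aryl group with an ortho prenyl substituent. This slows the six-ring closure at Cβ relative to five-ring closure at Cα, adding to the aurone bias already caused by the alkoxy group ortho to the carbonyl on ring A.
- The route is about as long as the one chosen, but its risk is spread over four separate steps.

**Alternative 2:** Ring C is cut at C4–C4a, O1–C8a and O1–C2. Fluoride would convert silyl triflate A4 into aryne A5, which takes up the carboxylate oxygen of arylpropiolic acid A6 at C8a and its acyl carbon at C4a (insertion into the C–O bond). The resulting ynone closes to flavone A7.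
- The O5 acetal beside the triple bond steers the oxygen to C8a as needed, but the C8 prenyl group on the other side shields that same carbon.
- The ynone carries an aryl group with an ortho prenyl substituent, so 5-exo closure to an aurone competes with the 6-endo closure.
- A7 lacks O3, so a C3 lithiation, borylation and oxidation must follow in the presence of three prenyl groups.
- A4 and A6 each need about five steps, so the route is several steps longer than the one chosen.

**Alternative 3:** Ring A is cut at C4a–C5, C5–C6 and C7–C8, a benzannulation of Danheiser type on a preformed pyranone. The sequence is photochemical Wolff rearrangement of diazo ketone A8, [2+2] cycloaddition with a silyloxyalkyne, four-electron ring opening, and six-electron electrocyclisation onto the pyranone carbon that becomes C4a. After tautomerisation this would give A9 with O5 free and O7 silylated.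
- It spends the key step on the one ring that is cheap to buy.
- A8 already needs the hindered diprenyl ring B attached to a 3-alkoxy-4-pyranone acid, so the ring B problem is not solved but moved.
- It requires UV irradiation of a polyene substrate.
- C8 is left bare, so the C8 prenyl group still needs an O-prenylation and relay.

Key step: step 8

**Remarks on the chemistry.** tert-Butyl 2-methylbut-3-en-2-yl carbonate is taken to be a purchasable reagent. In Eu(fod)3, fod is 6,6,7,7,8,8,8-heptafluoro-2,2-dimethyloctane-3,5-dionate.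

## Route

Step 1
Reactants: 1 3,4-dihydroxybenzaldehyde
Product: 2 3-hydroxy-4-[(2-methylbut-3-en-2-yl)oxy]benzaldehyde
Conditions: tert-butyl 2-methylbut-3-en-2-yl carbonate (1.1 equiv), Pd(PPh3)4 (2 mol %), THF, 0 °C
Reagents that add atoms: tert-butyl 2-methylbut-3-en-2-yl carbonate, CC(C)(C)OC(=O)OC(C)(C)C=C
Why: Decarboxylative allylic etherification of Tsuji–Trost type under zerovalent palladium catalysis: the tert-butoxide set free deprotonates the more acidic 4-OH (para to the formyl group), and this phenoxide should attack the more substituted end of the 1,1-dimethylallyl palladium complex under kinetic control at low temperature, giving the tertiary ether; no stereocentre is formed.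

Step 2
Reactants: 2 3-hydroxy-4-[(2-methylbut-3-en-2-yl)oxy]benzaldehyde
Product: 3 4-[(2-methylbut-3-en-2-yl)oxy]-3-[(3-methylbut-2-en-1-yl)oxy]benzaldehyde
Conditions: prenyl bromide (1.2 equiv), K2CO3, DMF, rt
Reagents that add atoms: 1-bromo-3-methylbut-2-ene (prenyl bromide), CC(C)=CCBr
Why: Williamson etherification of the one remaining phenol; room temperature is kept because the neighbouring tertiary allyl ether would begin its Claisen shift on heating.

Step 3
Reactants: 4 1-(2,4,6-trihydroxyphenyl)ethan-1-one
Product: 5 1-[2,6-dihydroxy-4-(methoxymethoxy)phenyl]ethan-1-one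
Conditions: MOMCl (1.0 equiv), i-Pr2NEt, THF, 0 °C
Reagents that add atoms: chloromethyl methyl ether, COCCl
Why: Selective acetal formation: the 4-OH is the only hydroxyl of 4 that is not locked in a hydrogen bond to the acetyl carbonyl and is the most acidic, so one equivalent of the chloride should mark the future O7.

Step 4
Reactants: 5 1-[2,6-dihydroxy-4-(methoxymethoxy)phenyl]ethan-1-one
Product: 6 1-{2-hydroxy-4-(methoxymethoxy)-6-[(3-methylbut-2-en-1-yl)oxy]phenyl}ethan-1-one
Conditions: prenyl bromide (1.05 equiv), K2CO3, acetone, 50 °C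
Reagents that add atoms: 1-bromo-3-methylbut-2-ene (prenyl bromide), CC(C)=CCBr
Why: Williamson etherification of one of the two equivalent chelated hydroxyls; once one is alkylated the other is the sole, strongly hydrogen-bonded partner of the carbonyl and should not react further under K2CO3 in acetone.

Step 5
Reactants: 6 1-{2-hydroxy-4-(methoxymethoxy)-6-[(3-methylbut-2-en-1-yl)oxy]phenyl}ethan-1-one; 3 4-[(2-methylbut-3-en-2-yl)oxy]-3-[(3-methylbut-2-en-1-yl)oxy]benzaldehyde
Product: 8 (E)-1-{2-hydroxy-4-(methoxymethoxy)-6-[(3-methylbut-2-en-1-yl)oxy]phenyl}-3-{4-[(2-methylbut-3-en-2-yl)oxy]-3-[(3-methylbut-2-en-1-yl)oxy]phenyl}prop-2-en-1-one, via β-hydroxy ketone 7 (not isolated)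
Conditions: KOH, EtOH, rt
Reagents that add atoms: none
Why: Claisen–Schmidt condensation: the potassium enolate of 6 adds to the unhindered aldehyde 3 and the aldol 7 loses water by E1cB elimination; the E alkene is the thermodynamic product, and the allyl ethers and the acetal are stable to base at room temperature.

Step 6
Reactants: 8 (E)-1-{2-hydroxy-4-(methoxymethoxy)-6-[(3-methylbut-2-en-1-yl)oxy]phenyl}-3-{4-[(2-methylbut-3-en-2-yl)oxy]-3-[(3-methylbut-2-en-1-yl)oxy]phenyl}prop-2-en-1-one
Product: 10 3-hydroxy-7-(methoxymethoxy)-2-{4-[(2-methylbut-3-en-2-yl)oxy]-3-[(3-methylbut-2-en-1-yl)oxy]phenyl}-5-[(3-methylbut-2-en-1-yl)oxy]-4H-chromen-4-one, via trans-dihydroflavonol 9 (not isolated)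
Conditions: H2O2 (30 % aq), NaOH (aq), MeOH–THF, 0 °C to rt
Reagents that add atoms: hydrogen peroxide, OO
Why: Algar–Flynn–Oyamada reaction: the phenoxide closes O1–C2 by 6-endo conjugate addition while the enolate carbon C3 is oxidised by hydrogen peroxide to give racemic trans-dihydroflavonol 9, whose two stereocentres are erased by further oxidation to the flavonol; nucleophilic peroxide leaves the isolated alkenes alone, and the absence of an ortho substituent on ring B favours the six-ring over the aurone pathway.

Step 7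
Reactants: 10 3-hydroxy-7-(methoxymethoxy)-2-{4-[(2-methylbut-3-en-2-yl)oxy]-3-[(3-methylbut-2-en-1-yl)oxy]phenyl}-5-[(3-methylbut-2-en-1-yl)oxy]-4H-chromen-4-one
Product: 11 3,7-bis(methoxymethoxy)-2-{4-[(2-methylbut-3-en-2-yl)oxy]-3-[(3-methylbut-2-en-1-yl)oxy]phenyl}-5-[(3-methylbut-2-en-1-yl)oxy]-4H-chromen-4-one
Conditions: MOMCl, i-Pr2NEt, CH2Cl2, 0 °C to rt
Reagents that add atoms: chloromethyl methyl ether, COCCl
Why: O-alkylation of the acidic 3-hydroxyl, the only free OH, under amine base, so that no acidic enol is present to bind the europium catalyst or to protonate dienone intermediates in the key step.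

Step 8
Reactants: 11 3,7-bis(methoxymethoxy)-2-{4-[(2-methylbut-3-en-2-yl)oxy]-3-[(3-methylbut-2-en-1-yl)oxy]phenyl}-5-[(3-methylbut-2-en-1-yl)oxy]-4H-chromen-4-one
Product: 14 2-[4,5-dihydroxy-2,3-bis(3-methylbut-2-en-1-yl)phenyl]-5-hydroxy-3,7-bis(methoxymethoxy)-8-(3-methylbut-2-en-1-yl)-4H-chromen-4-one, via C5'-prenyl phenol 12 (not isolated), via 8-prenyl 5-hydroxy ether 13 (not isolated)
Conditions: NaHCO3, PhCl, 110 °C; then Eu(fod)3 (0.2 equiv), 110 to 130 °C, Ar, one pot
Reagents that add atoms: none
Why: Three aryl allyl ether [3,3] shifts are run in one flask. The tertiary ether at O4' rearranges first (ortho-Claisen shift to C5', the only ortho carbon that bears hydrogen) and enolisation gives 12 with a normal prenyl group. Eu(fod)3, chelated between the C4 carbonyl and O5, then drives the O5 prenyl ether to C6, and because that carbon now carries a crowded 1,1-dimethylallyl group a Cope shift passes it on to C8, para to O5, giving 13 after enolisation. The O3' prenyl ether follows the same Claisen–Cope relay through C2' (or ipso through C4') to C6', para to O3', giving 14. The closest known reaction types are the europium-catalysed para-Claisen–Cope rearrangement of 5-O-prenyl flavonoids and the ortho-Claisen rearrangement of aryl 1,1-dimethylallyl ethers. No ring is closed and no stereocentre is formed, so the step needs positional selectivity only. C5' is secured by the oxygen-blocked C3' position and C8 by the chelate and the fused C4a position, while C6' over C2' rests on the strain of a quaternary carbon wedged between C1' and O3', which should make the Cope shift faster than enolisation, helped by NaHCO3, which keeps away acid that would speed enolisation or close chroman rings. The acetals at O3 and O7 cannot migrate, so C6 and C2 stay untouched.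

Step 9
Reactants: 14 2-[4,5-dihydroxy-2,3-bis(3-methylbut-2-en-1-yl)phenyl]-5-hydroxy-3,7-bis(methoxymethoxy)-8-(3-methylbut-2-en-1-yl)-4H-chromen-4-one
Product: 16 Broussoflavonol G, via 7-O-methoxymethyl ether 15 (not isolated)
Conditions: HCl (3 M aq), MeOH, 45 °C, Ar
Reagents that add atoms: none
Why: Acid-catalysed solvolysis of the two methoxymethyl acetals (the enol acetal at O3 first, giving 15, then the aryl acetal at O7); dilute acid at moderate temperature under argon is chosen because the prenyl groups at C8 and C5' sit beside free phenols and would close chroman rings under stronger acid.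

## Compound list

1 | 3,4-dihydroxybenzaldehyde | O=Cc1ccc(O)c(O)c1 | starting material
2 | 3-hydroxy-4-[(2-methylbut-3-en-2-yl)oxy]benzaldehyde | O=Cc1ccc(OC(C)(C)C=C)c(O)c1 | intermediate
3 | 4-[(2-methylbut-3-en-2-yl)oxy]-3-[(3-methylbut-2-en-1-yl)oxy]benzaldehyde | O=Cc1ccc(OC(C)(C)C=C)c(OCC=C(C)C)c1 | intermediate
4 | 1-(2,4,6-trihydroxyphenyl)ethan-1-one | CC(=O)c1c(O)cc(O)cc1O | starting material
5 | 1-[2,6-dihydroxy-4-(methoxymethoxy)phenyl]ethan-1-one | CC(=O)c1c(O)cc(OCOC)cc1O | intermediate
6 | 1-{2-hydroxy-4-(methoxymethoxy)-6-[(3-methylbut-2-en-1-yl)oxy]phenyl}ethan-1-one | CC(=O)c1c(O)cc(OCOC)cc1OCC=C(C)C | intermediate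
7 | 3-hydroxy-1-{2-hydroxy-4-(methoxymethoxy)-6-[(3-methylbut-2-en-1-yl)oxy]phenyl}-3-{4-[(2-methylbut-3-en-2-yl)oxy]-3-[(3-methylbut-2-en-1-yl)oxy]phenyl}propan-1-one (racemic) | O=C(CC(O)c1ccc(OC(C)(C)C=C)c(OCC=C(C)C)c1)c1c(O)cc(OCOC)cc1OCC=C(C)C | intermediate (not isolated)
8 | (E)-1-{2-hydroxy-4-(methoxymethoxy)-6-[(3-methylbut-2-en-1-yl)oxy]phenyl}-3-{4-[(2-methylbut-3-en-2-yl)oxy]-3-[(3-methylbut-2-en-1-yl)oxy]phenyl}prop-2-en-1-one | O=C(/C=C/c1ccc(OC(C)(C)C=C)c(OCC=C(C)C)c1)c1c(O)cc(OCOC)cc1OCC=C(C)C | intermediate
9 | trans-3-hydroxy-7-(methoxymethoxy)-2-{4-[(2-methylbut-3-en-2-yl)oxy]-3-[(3-methylbut-2-en-1-yl)oxy]phenyl}-5-[(3-methylbut-2-en-1-yl)oxy]chroman-4-one (racemic; the 2R,3R enantiomer is drawn) | O=C1c2c(OCC=C(C)C)cc(OCOC)cc2O[C@H](c2ccc(OC(C)(C)C=C)c(OCC=C(C)C)c2)[C@H]1O | intermediate (not isolated)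
10 | 3-hydroxy-7-(methoxymethoxy)-2-{4-[(2-methylbut-3-en-2-yl)oxy]-3-[(3-methylbut-2-en-1-yl)oxy]phenyl}-5-[(3-methylbut-2-en-1-yl)oxy]-4H-chromen-4-one | O=c1c(O)c(-c2ccc(OC(C)(C)C=C)c(OCC=C(C)C)c2)oc2cc(OCOC)cc(OCC=C(C)C)c12 | intermediate
11 | 3,7-bis(methoxymethoxy)-2-{4-[(2-methylbut-3-en-2-yl)oxy]-3-[(3-methylbut-2-en-1-yl)oxy]phenyl}-5-[(3-methylbut-2-en-1-yl)oxy]-4H-chromen-4-one | O=c1c(OCOC)c(-c2ccc(OC(C)(C)C=C)c(OCC=C(C)C)c2)oc2cc(OCOC)cc(OCC=C(C)C)c12 | intermediate
12 | 2-{4-hydroxy-3-(3-methylbut-2-en-1-yl)-5-[(3-methylbut-2-en-1-yl)oxy]phenyl}-3,7-bis(methoxymethoxy)-5-[(3-methylbut-2-en-1-yl)oxy]-4H-chromen-4-one | O=c1c(OCOC)c(-c2cc(CC=C(C)C)c(O)c(OCC=C(C)C)c2)oc2cc(OCOC)cc(OCC=C(C)C)c12 | intermediate (not isolated)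
13 | 5-hydroxy-2-{4-hydroxy-3-(3-methylbut-2-en-1-yl)-5-[(3-methylbut-2-en-1-yl)oxy]phenyl}-3,7-bis(methoxymethoxy)-8-(3-methylbut-2-en-1-yl)-4H-chromen-4-one | O=c1c(OCOC)c(-c2cc(CC=C(C)C)c(O)c(OCC=C(C)C)c2)oc2c(CC=C(C)C)c(OCOC)cc(O)c12 | intermediate (not isolated)
14 | 2-[4,5-dihydroxy-2,3-bis(3-methylbut-2-en-1-yl)phenyl]-5-hydroxy-3,7-bis(methoxymethoxy)-8-(3-methylbut-2-en-1-yl)-4H-chromen-4-one | O=c1c(OCOC)c(-c2c(CC=C(C)C)c(CC=C(C)C)c(O)c(O)c2)oc2c(CC=C(C)C)c(OCOC)cc(O)c12 | intermediate
15 | 2-[4,5-dihydroxy-2,3-bis(3-methylbut-2-en-1-yl)phenyl]-3,5-dihydroxy-7-(methoxymethoxy)-8-(3-methylbut-2-en-1-yl)-4H-chromen-4-one | O=c1c(O)c(-c2c(CC=C(C)C)c(CC=C(C)C)c(O)c(O)c2)oc2c(CC=C(C)C)c(OCOC)cc(O)c12 | intermediate (not isolated)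
16 | Broussoflavonol G, 2-[4,5-dihydroxy-2,3-bis(3-methylbut-2-en-1-yl)phenyl]-3,5,7-trihydroxy-8-(3-methylbut-2-en-1-yl)-4H-chromen-4-one | CC(C)=CCc1c(-c2oc3c(CC=C(C)C)c(O)cc(O)c3c(=O)c2O)cc(O)c(O)c1CC=C(C)C | target

## Step count and least certain steps

Total step count: 9.
Longest linear sequence: 7 steps (steps 3, 4, 5, 6, 7, 8, 9 from 4; the branch from 1 through steps 1, 2, 5, 6, 7, 8, 9 is equally long).

**Step 8 (key step).**
- What may go wrong: enolisation of the ring B ortho-dienone at C2' before the Cope shift, which would stop the relay with a 1,1-dimethylallyl group at C2'. This is the main risk, because ring B has no carbonyl beside O3' to hold the catalyst as ring A has. Lesser risks are loss of the tertiary allyl group by ionisation before it migrates, and chroman closure of the ortho-prenyl phenols once they form.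
- Fallback: the ring A relay, which has the closest precedent, is kept, and the ring B prenyl groups are brought in by cross-coupling. The fallback sets out from ketone 6 and comes back to the route at target 16. Commercial 2,3-dibromo-4-hydroxy-5-methoxybenzaldehyde F1 is demethylated (BBr3, CH2Cl2, −78 to 0 °C) to 2,3-dibromo-4,5-dihydroxybenzaldehyde F2 and protected (MOMCl, i-Pr2NEt) as 2,3-dibromo-4,5-bis(methoxymethoxy)benzaldehyde F3. Claisen–Schmidt condensation of F3 with 6 (KOH, EtOH) gives the dibromo chalcone F4, Algar–Flynn–Oyamada oxidation gives the dibromo flavonol F5, and MOMCl with i-Pr2NEt gives its 3-O-acetal F6. The ring A Claisen–Cope relay alone (Eu(fod)3, NaHCO3, PhCl, 85 °C) should then give the 8-prenyl 5-hydroxy dibromide F7. A double Stille coupling with tributyl(3-methylbut-2-en-1-yl)stannane (Pd(PPh3)4, DMF, 100 °C) replaces both bromines by prenyl groups to give the tetra-acetal F8. The acid conditions of step 9 remove the four acetals and give 16.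

**Step 1.**
- What may go wrong: isomerisation of the kinetic tertiary ether to the linear prenyl ether through re-ionisation by the palladium catalyst, made easier because the para-formyl phenoxide is a good leaving group; and alkylation of the second hydroxyl.
- Fallback: it sets out from 1 and comes back at 2. Propargylation with 3-chloro-3-methylbut-1-yne (CuCl2 catalyst, DBU, MeCN, 0 °C) gives 3-hydroxy-4-[(2-methylbut-3-yn-2-yl)oxy]benzaldehyde F9. Semi-hydrogenation (H2, Pd/CaCO3 poisoned with Pb(OAc)2, quinoline, EtOAc) then gives 2 without any allyl-metal intermediate.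

**Step 6.**
- What may go wrong: five-ring closure at Cα to an aurone, favoured because the prenyloxy group ortho to the carbonyl twists the enone out of the plane of ring A; and incomplete oxidation of 9.
- Fallback: O3 is introduced through a C3 anion and not by peroxide attack on the enone. It sets out from 8 and comes back at 10. Base-mediated oxa-Michael closure (NaOAc, EtOH, 70 °C) gives the racemic flavanone F10. Dehydrogenation with 2-iodoxybenzoic acid (DMSO, 70 °C) gives the flavone F11. C3 lithiation (LDA, THF, −78 °C), borylation with B(OMe)3 and oxidation with alkaline H2O2 then give 10.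

**Step 4.**
- What may go wrong: C-alkylation of the electron-rich phloroglucinol ring by the allylic bromide, and alkylation of both chelated hydroxyls.
- Fallback: it sets out from 5 and comes back at 6, with no new compound. A Mitsunobu etherification with 3-methylbut-2-en-1-ol (PPh3, diisopropyl azodicarboxylate, THF, 0 °C) activates the alcohol and not the phenol, so no phenoxide is present to react at carbon.

## Further compounds

F1 | step 8 | 2,3-dibromo-4-hydroxy-5-methoxybenzaldehyde | O=Cc1cc(OC)c(O)c(Br)c1Br
F2 | step 8 | 2,3-dibromo-4,5-dihydroxybenzaldehyde | O=Cc1cc(O)c(O)c(Br)c1Br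
F3 | step 8 | 2,3-dibromo-4,5-bis(methoxymethoxy)benzaldehyde | O=Cc1cc(OCOC)c(OCOC)c(Br)c1Br
F4 | step 8 | (E)-3-[2,3-dibromo-4,5-bis(methoxymethoxy)phenyl]-1-{2-hydroxy-4-(methoxymethoxy)-6-[(3-methylbut-2-en-1-yl)oxy]phenyl}prop-2-en-1-one | O=C(/C=C/c1cc(OCOC)c(OCOC)c(Br)c1Br)c1c(O)cc(OCOC)cc1OCC=C(C)C
F5 | step 8 | 2-[2,3-dibromo-4,5-bis(methoxymethoxy)phenyl]-3-hydroxy-7-(methoxymethoxy)-5-[(3-methylbut-2-en-1-yl)oxy]-4H-chromen-4-one | O=c1c(O)c(-c2cc(OCOC)c(OCOC)c(Br)c2Br)oc2cc(OCOC)cc(OCC=C(C)C)c12
F6 | step 8 | 2-[2,3-dibromo-4,5-bis(methoxymethoxy)phenyl]-3,7-bis(methoxymethoxy)-5-[(3-methylbut-2-en-1-yl)oxy]-4H-chromen-4-one | O=c1c(OCOC)c(-c2cc(OCOC)c(OCOC)c(Br)c2Br)oc2cc(OCOC)cc(OCC=C(C)C)c12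
F7 | step 8 | 2-[2,3-dibromo-4,5-bis(methoxymethoxy)phenyl]-5-hydroxy-3,7-bis(methoxymethoxy)-8-(3-methylbut-2-en-1-yl)-4H-chromen-4-one | O=c1c(OCOC)c(-c2cc(OCOC)c(OCOC)c(Br)c2Br)oc2c(CC=C(C)C)c(OCOC)cc(O)c12
F8 | step 8 | 2-[4,5-bis(methoxymethoxy)-2,3-bis(3-methylbut-2-en-1-yl)phenyl]-5-hydroxy-3,7-bis(methoxymethoxy)-8-(3-methylbut-2-en-1-yl)-4H-chromen-4-one | O=c1c(OCOC)c(-c2cc(OCOC)c(OCOC)c(CC=C(C)C)c2CC=C(C)C)oc2c(CC=C(C)C)c(OCOC)cc(O)c12
F9 | step 1 | 3-hydroxy-4-[(2-methylbut-3-yn-2-yl)oxy]benzaldehyde | O=Cc1ccc(OC(C)(C)C#C)c(O)c1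
F10 | step 6 | 7-(methoxymethoxy)-2-{4-[(2-methylbut-3-en-2-yl)oxy]-3-[(3-methylbut-2-en-1-yl)oxy]phenyl}-5-[(3-methylbut-2-en-1-yl)oxy]chroman-4-one (racemic) | O=C1CC(c2ccc(OC(C)(C)C=C)c(OCC=C(C)C)c2)Oc2cc(OCOC)cc(OCC=C(C)C)c12
F11 | step 6 | 7-(methoxymethoxy)-2-{4-[(2-methylbut-3-en-2-yl)oxy]-3-[(3-methylbut-2-en-1-yl)oxy]phenyl}-5-[(3-methylbut-2-en-1-yl)oxy]-4H-chromen-4-one | O=c1cc(-c2ccc(OC(C)(C)C=C)c(OCC=C(C)C)c2)oc2cc(OCOC)cc(OCC=C(C)C)c12
F0 | step 4 | none | none
A1 | alternative 1 | 4,5-bis(methoxymethoxy)-2,3-bis(3-methylbut-2-en-1-yl)benzaldehyde | O=Cc1cc(OCOC)c(OCOC)c(CC=C(C)C)c1CC=C(C)C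
A2 | alternative 1 | 1-[2-hydroxy-4,6-bis(methoxymethoxy)-3-(3-methylbut-2-en-1-yl)phenyl]ethan-1-one | CC(=O)c1c(O)c(CC=C(C)C)c(OCOC)cc1OCOC
A3 | alternative 1 | (E)-3-[4,5-bis(methoxymethoxy)-2,3-bis(3-methylbut-2-en-1-yl)phenyl]-1-[2-hydroxy-4,6-bis(methoxymethoxy)-3-(3-methylbut-2-en-1-yl)phenyl]prop-2-en-1-one | O=C(/C=C/c1cc(OCOC)c(OCOC)c(CC=C(C)C)c1CC=C(C)C)c1c(O)c(CC=C(C)C)c(OCOC)cc1OCOC
A4 | alternative 2 | 3,5-bis(methoxymethoxy)-2-(3-methylbut-2-en-1-yl)-6-(trimethylsilyl)phenyl trifluoromethanesulfonate | C[Si](C)(C)c1c(OCOC)cc(OCOC)c(CC=C(C)C)c1OS(=O)(=O)C(F)(F)F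
A5 | alternative 2 | 3,5-bis(methoxymethoxy)-6-(3-methylbut-2-en-1-yl)-1,2-didehydrobenzene | CC(C)=CCC1=C(OCOC)C=C(OCOC)C#C1
A6 | alternative 2 | 3-[4,5-bis(methoxymethoxy)-2,3-bis(3-methylbut-2-en-1-yl)phenyl]prop-2-ynoic acid | OC(=O)C#Cc1cc(OCOC)c(OCOC)c(CC=C(C)C)c1CC=C(C)C
A7 | alternative 2 | 2-[4,5-bis(methoxymethoxy)-2,3-bis(3-methylbut-2-en-1-yl)phenyl]-5,7-bis(methoxymethoxy)-8-(3-methylbut-2-en-1-yl)-4H-chromen-4-one | O=c1cc(-c2cc(OCOC)c(OCOC)c(CC=C(C)C)c2CC=C(C)C)oc2c(CC=C(C)C)c(OCOC)cc(OCOC)c12
A8 | alternative 3 | 2-[4,5-bis(methoxymethoxy)-2,3-bis(3-methylbut-2-en-1-yl)phenyl]-6-(diazoacetyl)-3-(methoxymethoxy)-4H-pyran-4-one | [N-]=[N+]=CC(=O)c1cc(=O)c(OCOC)c(-c2cc(OCOC)c(OCOC)c(CC=C(C)C)c2CC=C(C)C)o1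
A9 | alternative 3 | 2-[4,5-bis(methoxymethoxy)-2,3-bis(3-methylbut-2-en-1-yl)phenyl]-5-hydroxy-3-(methoxymethoxy)-7-[(triisopropylsilyl)oxy]-4H-chromen-4-one | O=c1c(OCOC)c(-c2cc(OCOC)c(OCOC)c(CC=C(C)C)c2CC=C(C)C)oc2cc(O[Si](C(C)C)(C(C)C)C(C)C)cc(O)c12
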